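Atom labels used throughout: ring A is C1(aryl)–O2–C3(=O)–C4–C5, ring B is C4–C5–C6–O7–C8(aryl). Compound numbers are bare numerals.

## Analysis of the target

Target 18 is a cis-fused 3,7-dioxabicyclo[3.3.0]octan-2-one: γ-lactone ring A shares the C4–C5 bond with tetrahydrofuran ring B, C1 carries a 4-hydroxy-3,5-dimethoxyphenyl group and C8 a 3,4-dihydroxyphenyl group. The four contiguous stereocentres are C1 (S), C5 (S), C4 (R) and C8 (S), i.e. (3S,3aS,6S,6aR) in furo[3,4-c]furan numbering. All four hydrogens lie on the convex face, so both aryl groups sit on the concave face: the C1 aryl is cis to C6 and the C8 aryl is cis to the carbonyl carbon C3. This endo,endo arrangement is the less stable one at both benzylic centres, so neither can be reached or repaired by equilibration. Both benzylic C–O bonds (C1–O2 and C8–O7) are para to oxygen donors and ionize under acid, and once the phenols are free they also open under base through quinone methides. O7 is β to the carbonyl, so enolization at C4 invites ring opening of ring B, and the catechol is air-sensitive. The difficulty is therefore an unsymmetrical pair of aryl groups, two contra-thermodynamic centres, one enantiomer, and an endgame that tolerates neither acid nor base. The feature used is that removing O2 contracts ring A to a cyclobutanone C1–C3–C4–C5 fused to ring B with its aryl group cis to C6, the endo adduct of an arylketene and a symmetrical cyclic alkene. The hydrogen to be replaced on C8 is β and cis to the C3 carbonyl, within reach of a directing group placed there.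

## Retrosynthetic reasoning

The three phenols are unmasked last. Benzyl ethers are chosen because hydrogenolysis is neutral, so 18 is traced to its tribenzyl ether 17.

The C8–aryl bond is cut next. The aryl group is cis to C3, and C3 is the only functional handle near C8. Ring A of 17 is therefore opened at O2–C3 to an amide of 9, giving 14 (and its activated form 15), and 14 is disconnected to the unarylated amide 11 and aryl iodide 13. The forward reaction must replace only the C8 hydrogen that is cis to the amide. The other β-hydrogen, on C5, is tertiary and trans to the amide, so there is no regiochemical competition. Carrying the C8 aryl group in from the start is not an option, because a substituent already on the alkene would end up on the convex face.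

Amide 11 is the silyl ether of hydroxy amide 10, which comes from lactone 8 and 9 by acyl transfer. The C1 hydroxyl has to be masked during the arylation so that it cannot expel the auxiliary early, and the amide has to be activated afterwards so that the lactone can re-form without acid.

Lactone 8 is traced to cyclobutanone 7 by removing O2. Both carbons flanking the ketone are secondary, so the regiochemistry of oxygen insertion is not a matter of substitution. It should favour C1 because C1 is benzylic and donor-substituted, whereas C4 is deactivated by the β-oxygen O7. Migration with retention carries the endo aryl group into the C1 configuration of 8. Because 7 is racemic, this oxidation is also where the enantiomers are separated, as a catalytic kinetic resolution. A dynamic resolution is not possible, since epimerizing the aryl centre of 7 gives a diastereomer, not the mirror image.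

Cyclobutanone 7 is cut at C1–C5 and C3–C4 into arylketene 6 and 2,5-dihydrofuran 5. This is the only disconnection that forms ring A's carbon skeleton, the cis ring fusion and the endo aryl centre at once, and the symmetry of 5 removes any regiochemical or facial question. The forward reaction has to outrun ketene dimerization.

Ketene 6 is made in the flask from acid chloride 4, which comes from acid 3, from the doubly benzylated ester 2, from commercial acid 1. Aryl iodide 13 comes from 12 by benzylation. Both branches are short and conventional, so the risk sits in the cycloaddition.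

## Alternatives that were turned down

Alternative 1: O7–C8, C4–C5 and O2–C3 are disconnected together, back to epoxy alcohol A2 and benzylidene malonate A3. Forward, a catalytic alkoxide base lets the alkoxide of A2 add reversibly to A3, the malonate anion opens the epoxide at C5 with inversion (closing ring B), and the freed C1 alkoxide lactonizes to A1. In its favour, three bonds and both rings form in one flask, C5 is set by a stereospecific displacement, and the absolute configuration of A2 would come from a Sharpless epoxidation with no loss of half the material. Against it, C8 is decided only by which reversible oxa-Michael adduct cyclizes faster, and nothing in the substrate forces the aryl group onto the concave face. The alkoxide of A2 is also open to Payne rearrangement and to attack at the electron-rich benzylic carbon. The extra ester on C4 of A1 must then be removed through a β-alkoxy malonic half acid that can itself ring-open. This alternative is stronger on convergence and on absolute stereocontrol. The chosen route instead has C8 set by a directing group rather than by a rate competition.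

Alternative 2: ring B is disconnected at C6–O7 back to aroylcyclopropane A5. Forward, catalytic iodide opens A5 at its CH2 carbon and the resulting keto ester enolate closes on oxygen (Cloke–Wilson rearrangement) to dihydrofuran A4. Ketone reduction, lactonization and hydrogenation of the C4=C8 enol ether from the convex face would follow. In its favour, it is the shortest route on paper, and the convex-face hydrogenation would set C4 and C8 correctly in the step that also removes the benzyl groups. Against it, all chirality of A4 rests on C5, a methine α to an aryl ketone and vinylogously α to the ester, which can racemize under the rearrangement conditions and in every later basic step. C1 would then depend on a ketone reduction with no evident facial control. Hydrogenating a tetrasubstituted push–pull alkene also competes with hydrogenolysis of the benzylic C–O bonds. The chosen route is longer, but C1 comes from the ketene approach geometry and is carried over with retention, and C5 is never enolizable.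

Alternative 3: O7–C8 is disconnected back to keto lactone A7. Forward, a strong protic acid with a silane hydride donor closes the hemiketal, ionizes it, and delivers hydride to C8 from the convex face while C4 settles into the cis fusion, giving A6 (identical with 17). In its favour, the endgame is the shortest, the facial sense of the reduction is well founded, and C4 corrects itself through the keto lactone enol. Against it, ionic hydrogenation conditions are the ones that ionize donor-substituted benzylic C–O bonds. The new C8–O7 ether can re-ionize and either epimerize to the exo aryl or be reduced to a ring-opened benzyl compound, and the C1–O2 bond is exposed as well. A7 must also already contain the less stable cis relation between the C1 aryl and C6, so that problem is only moved. It is stronger on step count after the lactone. The chosen route forms C8 in an acetate-buffered medium and never exposes it to strong acid.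

Key step: step 4

Assumption: which antipode of the phosphoric acid in step 5 oxidizes the (1S,5R,7S)-ketone faster cannot be read from the structures; the (R)-acid is written, and the (S)-acid would be used instead if the sense proves opposite.

## Route

Step 1
Reactants: 1 (4-hydroxy-3,5-dimethoxyphenyl)acetic acid
Product: 2 benzyl [4-(benzyloxy)-3,5-dimethoxyphenyl]acetate
Conditions: BnBr (2.5 equiv), K2CO3 (3 equiv), DMF, 60 °C
Reagents that add atoms: benzyl bromide, BrCc1ccccc1
Why: Williamson etherification of the phenoxide and O-alkylation of the carboxylate run together; K2CO3 is too weak to deprotonate the arylacetate α-carbon, so no C-benzylation is expected.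

Step 2
Reactants: 2 benzyl [4-(benzyloxy)-3,5-dimethoxyphenyl]acetate
Product: 3 [4-(benzyloxy)-3,5-dimethoxyphenyl]acetic acid
Conditions: 2 M aq. NaOH, THF/MeOH, rt; then HCl to pH 2
Reagents that add atoms: sodium hydroxide, [Na+].[OH-]
Why: Saponification cleaves the benzyl ester by acyl–oxygen fission and leaves the aryl benzyl ether untouched.

Step 3
Reactants: 3 [4-(benzyloxy)-3,5-dimethoxyphenyl]acetic acid
Product: 4 [4-(benzyloxy)-3,5-dimethoxyphenyl]acetyl chloride
Conditions: (COCl)2 (1.3 equiv), DMF (cat.), CH2Cl2, 0 °C to rt; concentrated and used crude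
Reagents that add atoms: oxalyl chloride, ClC(=O)C(=O)Cl
Why: Acid chloride formation through the chloroiminium (Vilsmeier-type) reagent gives only gaseous by-products, so crude 4 can be taken straight into the ketene generation.

Step 4
Reactants: 4 [4-(benzyloxy)-3,5-dimethoxyphenyl]acetyl chloride; 5 2,5-dihydrofuran
Product: 7 rac-(1S,5R,7S)-7-[4-(benzyloxy)-3,5-dimethoxyphenyl]-3-oxabicyclo[3.2.0]heptan-6-one (aryl endo; racemate; the enantiomer used later is drawn), via arylketene 6 (not isolated)
Conditions: Et3N (1.5 equiv), 5 (large excess as solvent, freshly distilled), 4 in toluene added over 8 h, reflux (about 66 °C)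
Reagents that add atoms: none
Why: Et3N removes HCl from 4 to give arylketene 6, which adds across the double bond of 5 in a concerted but asynchronous thermal [2+2] cycloaddition: the ketene carbonyl carbon bonds first to one alkene carbon (the future C3–C4 bond) and the aryl-bearing carbon then closes onto the other (the future C1–C5 bond), the alkene reacting suprafacially. The closest known reaction type is the thermal cycloaddition of monosubstituted ketenes, made in the flask from acid chlorides and tertiary amines, with cyclopentadiene and cyclic cis-alkenes to endo-7-substituted bicyclo[3.2.0]heptan-6-ones. The four-membered ring is closed by the cycloaddition itself, both σ bonds forming across one alkene in a single bimolecular event, fused to the existing five-membered ring. C4 and C5 come out cis because the alkene is held Z in its ring and keeps its geometry in a suprafacial addition. C1 is set by the approach geometry: the ketene meets the alkene edge-on with its hydrogen turned towards the ring, and the twist that closes the second bond swings the larger aryl group onto the concave face, cis to C6 and C8, so the less stable endo epimer is the kinetic product. Because 5 is symmetrical, there is no regiochemical or facial issue and a single racemic diastereomer is expected. The step needs cycloaddition to outrun ketene dimerization and the endo centre to survive: 5 is used as solvent, 4 is fed slowly to keep the stationary ketene concentration low, 5 is freed beforehand from its enol ether isomer (a far better ketenophile that would give a regioisomeric skeleton), and 7 is separated from amine and oxidized without storage.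

Step 5
Reactants: 7 rac-(1S,5R,7S)-7-[4-(benzyloxy)-3,5-dimethoxyphenyl]-3-oxabicyclo[3.2.0]heptan-6-one
Product: 8 (3S,3aS,6aR)-3-[4-(benzyloxy)-3,5-dimethoxyphenyl]tetrahydro-1H,3H-furo[3,4-c]furan-1-one
Conditions: (R)-3,3′-di(pyren-1-yl)-5,5′,6,6′,7,7′,8,8′-octahydro-1,1′-binaphthalene-2,2′-diyl hydrogen phosphate (10 mol %), 30% aq. H2O2 (0.5 equiv), CHCl3, −40 °C, stopped below half conversion; Na2S2O3 quench; recrystallization
Reagents that add atoms: hydrogen peroxide, OO
Why: Catalytic asymmetric Baeyer–Villiger oxidation run as a kinetic resolution: the chiral Brønsted acid binds ketone and H2O2 by hydrogen bonds, and in the Criegee adduct the benzylic, para-alkoxy-substituted C1 migrates with retention in preference to C4, which is also secondary but deactivated by the β-oxygen O7. This reaction type is known for cyclobutanones, including racemic fused ones, and uncatalysed oxidation by aqueous H2O2 is negligible at this temperature, so the matched (1S,5R,7S)-ketone should be converted to 8 while its mirror image stays behind and is removed by chromatography.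

Step 6
Reactants: 8 (3S,3aS,6aR)-3-[4-(benzyloxy)-3,5-dimethoxyphenyl]tetrahydro-1H,3H-furo[3,4-c]furan-1-one; 9 8-aminoquinoline
Product: 10 (3R,4S)-4-{(S)-[4-(benzyloxy)-3,5-dimethoxyphenyl](hydroxy)methyl}-N-(quinolin-8-yl)oxolane-3-carboxamide
Conditions: AlMe3 (2 equiv), 9 (2 equiv), CH2Cl2, 0 to 40 °C; aq. potassium sodium tartrate (KNaC4H4O6) work-up; crude product used directly
Reagents that add atoms: none
Why: Weinreb-type aminolysis: the dimethylaluminium amide of 9 opens the lactone at the acyl carbon, so no bond to C1, C4 or C5 is touched and the amide and the carbinol side chain stay cis on ring B.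

Step 7
Reactants: 10 (3R,4S)-4-{(S)-[4-(benzyloxy)-3,5-dimethoxyphenyl](hydroxy)methyl}-N-(quinolin-8-yl)oxolane-3-carboxamide
Product: 11 (3R,4S)-4-{(S)-[4-(benzyloxy)-3,5-dimethoxyphenyl][(tert-butyldimethylsilyl)oxy]methyl}-N-(quinolin-8-yl)oxolane-3-carboxamide
Conditions: TBSOTf (1.3 equiv), 2,6-lutidine (2 equiv), CH2Cl2, −78 to 0 °C
Reagents that add atoms: tert-butyldimethylsilyl triflate, CC(C)(C)[Si](C)(C)OS(=O)(=O)C(F)(F)F
Why: Silylation of the secondary benzylic alcohol blocks relactonization, which would expel the directing group during the hot arylation; any O-silyl imidate formed at the amide hydrolyses on work-up.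

Step 8
Reactants: 12 4-iodobenzene-1,2-diol
Product: 13 1,2-bis(benzyloxy)-4-iodobenzene
Conditions: BnBr (2.3 equiv), K2CO3, DMF, 50 °C, under N2
Reagents that add atoms: benzyl bromide, BrCc1ccccc1
Why: Double Williamson etherification; exclusion of air avoids oxidation of the catechol before it is capped.

Step 9
Reactants: 11 (3R,4S)-4-{(S)-[4-(benzyloxy)-3,5-dimethoxyphenyl][(tert-butyldimethylsilyl)oxy]methyl}-N-(quinolin-8-yl)oxolane-3-carboxamide; 13 1,2-bis(benzyloxy)-4-iodobenzene
Product: 14 (2S,3R,4S)-2-[3,4-bis(benzyloxy)phenyl]-4-{(S)-[4-(benzyloxy)-3,5-dimethoxyphenyl][(tert-butyldimethylsilyl)oxy]methyl}-N-(quinolin-8-yl)oxolane-3-carboxamide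
Conditions: Pd(OAc)2 (10 mol %), AgOAc (2 equiv), 13 (3 equiv), toluene, 110 °C, sealed tube
Reagents that add atoms: none
Why: Amide-directed C(sp3)–H arylation of a saturated oxacycle: the deprotonated amide and the quinoline nitrogen chelate divalent palladium, concerted metalation–deprotonation takes the C8 hydrogen that is cis to the amide (five-membered palladacycle cis-fused to ring B), oxidative addition of 13 gives tetravalent palladium and reductive elimination forms C8–aryl with retention, AgOAc taking up the iodide. The new centre C8 is thus set cis to C3 by the directing group, and the only other β-hydrogen (on C5) is tertiary and trans, out of reach.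

Step 10
Reactants: 14 (2S,3R,4S)-2-[3,4-bis(benzyloxy)phenyl]-4-{(S)-[4-(benzyloxy)-3,5-dimethoxyphenyl][(tert-butyldimethylsilyl)oxy]methyl}-N-(quinolin-8-yl)oxolane-3-carboxamide
Product: 15 tert-butyl {[(2S,3R,4S)-2-[3,4-bis(benzyloxy)phenyl]-4-{(S)-[4-(benzyloxy)-3,5-dimethoxyphenyl][(tert-butyldimethylsilyl)oxy]methyl}oxolan-3-yl]carbonyl}(quinolin-8-yl)carbamate
Conditions: Boc2O (3 equiv), DMAP (0.5 equiv), MeCN, 50 °C
Reagents that add atoms: di-tert-butyl dicarbonate, CC(C)(C)OC(=O)OC(=O)OC(C)(C)C
Why: N-Acylation of the secondary amide under DMAP catalysis gives a twisted N-acyl carbamate whose C–N bond is activated for acyl transfer; this is the standard way of unlocking 8-aminoquinoline amides without acid.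

Step 11
Reactants: 15 tert-butyl {[(2S,3R,4S)-2-[3,4-bis(benzyloxy)phenyl]-4-{(S)-[4-(benzyloxy)-3,5-dimethoxyphenyl][(tert-butyldimethylsilyl)oxy]methyl}oxolan-3-yl]carbonyl}(quinolin-8-yl)carbamate
Product: 17 (3S,3aS,6S,6aR)-6-[3,4-bis(benzyloxy)phenyl]-3-[4-(benzyloxy)-3,5-dimethoxyphenyl]tetrahydro-1H,3H-furo[3,4-c]furan-1-one, via hydroxy N-Boc imide 16 (not isolated)
Conditions: Bu4NF/AcOH (1:1, 1.5 equiv), THF, 0 °C to rt
Reagents that add atoms: none
Why: Buffered fluoride removes the silyl group and the freed C1 hydroxyl, held cis to the activated acyl group, attacks it in a 5-exo-trig acyl transfer that expels the carbamate anion and re-forms ring A. Attack on the Boc carbonyl would need a seven-membered transition state, and the buffered medium avoids both acid at the benzylic centres and enolization at C4.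

Step 12
Reactants: 17 (3S,3aS,6S,6aR)-6-[3,4-bis(benzyloxy)phenyl]-3-[4-(benzyloxy)-3,5-dimethoxyphenyl]tetrahydro-1H,3H-furo[3,4-c]furan-1-one
Product: 18 (3S,3aS,6S,6aR)-6-(3,4-dihydroxyphenyl)-3-(4-hydroxy-3,5-dimethoxyphenyl)tetrahydro-1H,3H-furo[3,4-c]furan-1-one
Conditions: H2 (1 atm), 10% Pd on carbon, EtOAc, rt; stopped when uptake ends; filtered and concentrated under N2
Reagents that add atoms: none
Why: Hydrogenolysis of the three aryl benzyl ethers is much faster than cleavage of the dialkyl-type benzylic C–O bonds of the bicycle, and the neutral medium avoids the acid- and base-induced epimerization at C1 and C8 to which the free phenols would be prone.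

## Compound list

1 | (4-hydroxy-3,5-dimethoxyphenyl)acetic acid | COc1cc(CC(=O)O)cc(OC)c1O | starting material
2 | benzyl [4-(benzyloxy)-3,5-dimethoxyphenyl]acetate | COc1cc(CC(=O)OCc2ccccc2)cc(OC)c1OCc1ccccc1 | intermediate
3 | [4-(benzyloxy)-3,5-dimethoxyphenyl]acetic acid | COc1cc(CC(=O)O)cc(OC)c1OCc1ccccc1 | intermediate
4 | [4-(benzyloxy)-3,5-dimethoxyphenyl]acetyl chloride | COc1cc(CC(=O)Cl)cc(OC)c1OCc1ccccc1 | intermediate
5 | 2,5-dihydrofuran | C1C=CCO1 | starting material
6 | [4-(benzyloxy)-3,5-dimethoxyphenyl]ketene | COc1cc(C=C=O)cc(OC)c1OCc1ccccc1 | intermediate (not isolated)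
7 | rac-(1S,5R,7S)-7-[4-(benzyloxy)-3,5-dimethoxyphenyl]-3-oxabicyclo[3.2.0]heptan-6-one (aryl endo; racemate, needed enantiomer drawn) | COc1cc([C@H]2C(=O)[C@@H]3[C@H]2COC3)cc(OC)c1OCc1ccccc1 | intermediate
8 | (3S,3aS,6aR)-3-[4-(benzyloxy)-3,5-dimethoxyphenyl]tetrahydro-1H,3H-furo[3,4-c]furan-1-one | COc1cc([C@H]2OC(=O)[C@@H]3[C@H]2COC3)cc(OC)c1OCc1ccccc1 | intermediate
9 | 8-aminoquinoline | Nc1cccc2cccnc12 | starting material
10 | (3R,4S)-4-{(S)-[4-(benzyloxy)-3,5-dimethoxyphenyl](hydroxy)methyl}-N-(quinolin-8-yl)oxolane-3-carboxamide | COc1cc([C@@H](O)[C@@H]2COC[C@@H]2C(=O)Nc2cccc3cccnc23)cc(OC)c1OCc1ccccc1 | intermediate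
11 | (3R,4S)-4-{(S)-[4-(benzyloxy)-3,5-dimethoxyphenyl][(tert-butyldimethylsilyl)oxy]methyl}-N-(quinolin-8-yl)oxolane-3-carboxamide | COc1cc([C@@H](O[Si](C)(C)C(C)(C)C)[C@@H]2COC[C@@H]2C(=O)Nc2cccc3cccnc23)cc(OC)c1OCc1ccccc1 | intermediate
12 | 4-iodobenzene-1,2-diol | Oc1ccc(I)cc1O | starting material
13 | 1,2-bis(benzyloxy)-4-iodobenzene | Ic1ccc(OCc2ccccc2)c(OCc2ccccc2)c1 | intermediate
14 | (2S,3R,4S)-2-[3,4-bis(benzyloxy)phenyl]-4-{(S)-[4-(benzyloxy)-3,5-dimethoxyphenyl][(tert-butyldimethylsilyl)oxy]methyl}-N-(quinolin-8-yl)oxolane-3-carboxamide | COc1cc([C@@H](O[Si](C)(C)C(C)(C)C)[C@@H]2CO[C@H](c3ccc(OCc4ccccc4)c(OCc4ccccc4)c3)[C@@H]2C(=O)Nc2cccc3cccnc23)cc(OC)c1OCc1ccccc1 | intermediate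
15 | tert-butyl {[(2S,3R,4S)-2-[3,4-bis(benzyloxy)phenyl]-4-{(S)-[4-(benzyloxy)-3,5-dimethoxyphenyl][(tert-butyldimethylsilyl)oxy]methyl}oxolan-3-yl]carbonyl}(quinolin-8-yl)carbamate | COc1cc([C@@H](O[Si](C)(C)C(C)(C)C)[C@@H]2CO[C@H](c3ccc(OCc4ccccc4)c(OCc4ccccc4)c3)[C@@H]2C(=O)N(C(=O)OC(C)(C)C)c2cccc3cccnc23)cc(OC)c1OCc1ccccc1 | intermediate
16 | tert-butyl {[(2S,3R,4S)-2-[3,4-bis(benzyloxy)phenyl]-4-{(S)-[4-(benzyloxy)-3,5-dimethoxyphenyl](hydroxy)methyl}oxolan-3-yl]carbonyl}(quinolin-8-yl)carbamate | COc1cc([C@@H](O)[C@@H]2CO[C@H](c3ccc(OCc4ccccc4)c(OCc4ccccc4)c3)[C@@H]2C(=O)N(C(=O)OC(C)(C)C)c2cccc3cccnc23)cc(OC)c1OCc1ccccc1 | intermediate (not isolated)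
17 | (3S,3aS,6S,6aR)-6-[3,4-bis(benzyloxy)phenyl]-3-[4-(benzyloxy)-3,5-dimethoxyphenyl]tetrahydro-1H,3H-furo[3,4-c]furan-1-one | COc1cc([C@H]2OC(=O)[C@@H]3[C@H]2CO[C@@H]3c2ccc(OCc4ccccc4)c(OCc4ccccc4)c2)cc(OC)c1OCc1ccccc1 | intermediate
18 | (3S,3aS,6S,6aR)-6-(3,4-dihydroxyphenyl)-3-(4-hydroxy-3,5-dimethoxyphenyl)tetrahydro-1H,3H-furo[3,4-c]furan-1-one | COc1cc([C@H]2OC(=O)[C@@H]3[C@H]2CO[C@@H]3c2ccc(O)c(O)c2)cc(OC)c1O | target

## Step count and least certain steps

Total step count: 12. Longest linear sequence: 11 steps (steps 1–7 and 9–12, from 1 to 18); step 8 is a one-step side branch.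

Step 4 (key step). Dimerization and self-acylation of the ketene may outrun the cycloaddition, because an arylketene is only moderately electrophilic and the alkene of 5 is unactivated and inductively deactivated by its two allylic C–O bonds. The aryl centre may also partly epimerize to exo under the amine. Fallback, from 3 back to 7: the dianion of 3 (LiN(iPr)2, THF, −78 °C) is chlorinated with CCl4 to 2-chloro-2-[4-(benzyloxy)-3,5-dimethoxyphenyl]acetic acid F1, which (COCl)2 converts to 2-chloro-2-[4-(benzyloxy)-3,5-dimethoxyphenyl]acetyl chloride F2. Et3N in excess 5 then generates the more electrophilic [4-(benzyloxy)-3,5-dimethoxyphenyl](chloro)ketene F3, which should add to the alkene to give 7-chloro-7-[4-(benzyloxy)-3,5-dimethoxyphenyl]-3-oxabicyclo[3.2.0]heptan-6-one F4 (either configuration at the chlorinated carbon). Zn dust in AcOH removes the chlorine through the zinc enolate, which is protonated on the open convex face, placing the aryl group endo and giving 7.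

Step 5. Discrimination between the enantiomers of 7 may be too weak for 8 of high enantiomeric purity at useful conversion, since the catalyst must distinguish two ketones that differ only in the sense of a compact bicyclic core. Partial epimerization of 7 before oxidation would add the C1-epimeric lactone. Fallback, from 7 back to 8: oxidation with mCPBA/NaHCO3 in CH2Cl2 at 0 °C gives the racemic lactone, that is 8 together with its mirror image (3R,3aR,6aS)-3-[4-(benzyloxy)-3,5-dimethoxyphenyl]tetrahydro-1H,3H-furo[3,4-c]furan-1-one F5. The two are separated by preparative chromatography on a chiral stationary phase.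

Step 9. Palladation at C8 may be slowed by the cis side chain on C5, which makes the product an all-cis trisubstituted oxolane. The α-carbon C4 may epimerize at 110 °C, after which the amide can no longer close ring A. The benzylic silyl ether may also be lost, with early lactonization expelling the auxiliary. Fallback, from 8 back to 17, with a different auxiliary whose thioether arm is smaller and more labile:
- AlMe3-mediated opening of 8 with 2-(methylsulfanyl)aniline gives (3R,4S)-4-{(S)-[4-(benzyloxy)-3,5-dimethoxyphenyl](hydroxy)methyl}-N-[2-(methylsulfanyl)phenyl]oxolane-3-carboxamide F6.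
- Silylation as in step 7 gives the corresponding tert-butyldimethylsilyl ether F7.
- Arylation with 13 (Pd(OAc)2, AgOAc) gives (2S,3R,4S)-2-[3,4-bis(benzyloxy)phenyl]-4-{(S)-[4-(benzyloxy)-3,5-dimethoxyphenyl][(tert-butyldimethylsilyl)oxy]methyl}-N-[2-(methylsulfanyl)phenyl]oxolane-3-carboxamide F8.
- Boc2O/DMAP gives its N-Boc derivative F9, and buffered Bu4NF then closes the lactone to 17.

Step 11. The open-chain activated imide may enolize at C4 before the ring closes (epimerization, or β-elimination of O7), or the Boc group may be lost, because fluoride is basic and the imide α-hydrogen is acidic. Fallback, from 15 back to 17: LiOH/H2O2 in THF/H2O at 0 °C cleaves the activated amide to (2S,3R,4S)-2-[3,4-bis(benzyloxy)phenyl]-4-{(S)-[4-(benzyloxy)-3,5-dimethoxyphenyl][(tert-butyldimethylsilyl)oxy]methyl}oxolane-3-carboxylic acid F10. Desilylation of F10 with buffered Bu4NF should be followed by spontaneous lactonization of the cis hydroxy acid (or closure with a carbodiimide) to 17.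

Step 12. Over-reduction may occur by hydrogenolysis of the benzylic C1–O2 or C8–O7 bonds once the aryl ethers are gone, because both bonds are benzylic and the freed phenols increase their lability. Fallback, from 17 directly to 18: Lewis-acid debenzylation with BCl3 and pentamethylbenzene as cation scavenger in CH2Cl2 at −78 °C, quenched cold with MeOH. No new compound is made on the way (entry F0 below).

## Further compounds

F1 | step 4 | 2-chloro-2-[4-(benzyloxy)-3,5-dimethoxyphenyl]acetic acid (racemic) | COc1cc(C(Cl)C(=O)O)cc(OC)c1OCc1ccccc1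
F2 | step 4 | 2-chloro-2-[4-(benzyloxy)-3,5-dimethoxyphenyl]acetyl chloride (racemic) | COc1cc(C(Cl)C(=O)Cl)cc(OC)c1OCc1ccccc1
F3 | step 4 | [4-(benzyloxy)-3,5-dimethoxyphenyl](chloro)ketene | COc1cc(C(Cl)=C=O)cc(OC)c1OCc1ccccc1
F4 | step 4 | 7-chloro-7-[4-(benzyloxy)-3,5-dimethoxyphenyl]-3-oxabicyclo[3.2.0]heptan-6-one (racemic; cis ring fusion; either configuration at C7) | COc1cc(C2(Cl)C(=O)[C@@H]3[C@H]2COC3)cc(OC)c1OCc1ccccc1
F5 | step 5 | (3R,3aR,6aS)-3-[4-(benzyloxy)-3,5-dimethoxyphenyl]tetrahydro-1H,3H-furo[3,4-c]furan-1-one | COc1cc([C@@H]2OC(=O)[C@H]3[C@@H]2COC3)cc(OC)c1OCc1ccccc1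
F6 | step 9 | (3R,4S)-4-{(S)-[4-(benzyloxy)-3,5-dimethoxyphenyl](hydroxy)methyl}-N-[2-(methylsulfanyl)phenyl]oxolane-3-carboxamide | COc1cc([C@@H](O)[C@@H]2COC[C@@H]2C(=O)Nc2ccccc2SC)cc(OC)c1OCc1ccccc1
F7 | step 9 | (3R,4S)-4-{(S)-[4-(benzyloxy)-3,5-dimethoxyphenyl][(tert-butyldimethylsilyl)oxy]methyl}-N-[2-(methylsulfanyl)phenyl]oxolane-3-carboxamide | COc1cc([C@@H](O[Si](C)(C)C(C)(C)C)[C@@H]2COC[C@@H]2C(=O)Nc2ccccc2SC)cc(OC)c1OCc1ccccc1
F8 | step 9 | (2S,3R,4S)-2-[3,4-bis(benzyloxy)phenyl]-4-{(S)-[4-(benzyloxy)-3,5-dimethoxyphenyl][(tert-butyldimethylsilyl)oxy]methyl}-N-[2-(methylsulfanyl)phenyl]oxolane-3-carboxamide | COc1cc([C@@H](O[Si](C)(C)C(C)(C)C)[C@@H]2CO[C@H](c3ccc(OCc4ccccc4)c(OCc4ccccc4)c3)[C@@H]2C(=O)Nc2ccccc2SC)cc(OC)c1OCc1ccccc1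
F9 | step 9 | tert-butyl {[(2S,3R,4S)-2-[3,4-bis(benzyloxy)phenyl]-4-{(S)-[4-(benzyloxy)-3,5-dimethoxyphenyl][(tert-butyldimethylsilyl)oxy]methyl}oxolan-3-yl]carbonyl}[2-(methylsulfanyl)phenyl]carbamate | COc1cc([C@@H](O[Si](C)(C)C(C)(C)C)[C@@H]2CO[C@H](c3ccc(OCc4ccccc4)c(OCc4ccccc4)c3)[C@@H]2C(=O)N(C(=O)OC(C)(C)C)c2ccccc2SC)cc(OC)c1OCc1ccccc1
F10 | step 11 | (2S,3R,4S)-2-[3,4-bis(benzyloxy)phenyl]-4-{(S)-[4-(benzyloxy)-3,5-dimethoxyphenyl][(tert-butyldimethylsilyl)oxy]methyl}oxolane-3-carboxylic acid | COc1cc([C@@H](O[Si](C)(C)C(C)(C)C)[C@@H]2CO[C@H](c3ccc(OCc4ccccc4)c(OCc4ccccc4)c3)[C@@H]2C(=O)O)cc(OC)c1OCc1ccccc1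
F0 | step 12 | none | none
A1 | alternative 1 | benzyl 6-[3,4-bis(benzyloxy)phenyl]-3-[4-(benzyloxy)-3,5-dimethoxyphenyl]-1-oxotetrahydro-1H,3H-furo[3,4-c]furan-6a-carboxylate (ring centres as in 17) | COc1cc([C@H]2OC(=O)[C@]3(C(=O)OCc4ccccc4)[C@H]2CO[C@@H]3c2ccc(OCc4ccccc4)c(OCc4ccccc4)c2)cc(OC)c1OCc1ccccc1
A2 | alternative 1 | [(2R,3R)-3-[4-(benzyloxy)-3,5-dimethoxyphenyl]oxiran-2-yl]methanol | OC[C@H]1O[C@@H]1c1cc(OC)c(OCc2ccccc2)c(OC)c1
A3 | alternative 1 | dibenzyl 2-[3,4-bis(benzyloxy)benzylidene]propanedioate | O=C(OCc1ccccc1)C(=Cc1ccc(OCc2ccccc2)c(OCc2ccccc2)c1)C(=O)OCc1ccccc1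
A4 | alternative 2 | methyl (4S)-2-[3,4-bis(benzyloxy)phenyl]-4-[4-(benzyloxy)-3,5-dimethoxybenzoyl]-4,5-dihydrofuran-3-carboxylate | COC(=O)C1=C(c2ccc(OCc3ccccc3)c(OCc3ccccc3)c2)OC[C@H]1C(=O)c1cc(OC)c(OCc2ccccc2)c(OC)c1
A5 | alternative 2 | methyl (2R)-1-[3,4-bis(benzyloxy)benzoyl]-2-[4-(benzyloxy)-3,5-dimethoxybenzoyl]cyclopropane-1-carboxylate (either configuration at C1) | COC(=O)C1(C(=O)c2ccc(OCc3ccccc3)c(OCc3ccccc3)c2)C[C@H]1C(=O)c1cc(OC)c(OCc2ccccc2)c(OC)c1
A6 | alternative 3 | (3S,3aS,6S,6aR)-6-[3,4-bis(benzyloxy)phenyl]-3-[4-(benzyloxy)-3,5-dimethoxyphenyl]tetrahydro-1H,3H-furo[3,4-c]furan-1-one (identical with 17) | COc1cc([C@H]2OC(=O)[C@@H]3[C@H]2CO[C@@H]3c2ccc(OCc4ccccc4)c(OCc4ccccc4)c2)cc(OC)c1OCc1ccccc1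
A7 | alternative 3 | (4S,5S)-3-[3,4-bis(benzyloxy)benzoyl]-5-[4-(benzyloxy)-3,5-dimethoxyphenyl]-4-(hydroxymethyl)oxolan-2-one (C3 epimerizable) | COc1cc([C@H]2OC(=O)C(C(=O)c3ccc(OCc4ccccc4)c(OCc4ccccc4)c3)[C@H]2CO)cc(OC)c1OCc1ccccc1
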